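Start from the run so far on this very flask, which is also the flask asked about.

- eta: starting material 1.5 M; reagent 1.3 equiv; the very flask that is asked about, followed so far
- flask: starting material 1.5 M; reagent 1.30 equiv; time 2.5 h

eta run (percent of the starting material charged)

| time / min | mono adduct / % | tris adduct / % |
|---|---|---|
| 1.50 | 28.5 | 1.1 |
| 3.00 | 38.0 | 3.6 |
| 6.00 | 41.1 | 6.4 |
| 12.0 | 39.1 | 9.6 |
| 25.0 | 37.8 | 11.1 |
| 50.0 | 37.5 | 10.8 |

(each reading ± 0.5 percentage points)



* the moment within 2.5 h at which there is most mono adduct
* the amount of mono adduct, in percent of the starting material charged, at that time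
* the first time at which mono adduct reaches 20%, in the same percent, in min

Read two amounts from the run. The first is the sag S, the top mono adduct reading less the last one: 3.6 percentage points. The second is the scatter of a reading, 0.5 points.

Their ratio is 7.20, so treat the top at 6.00 min as a real maximum standing clear of the plateau. The last two readings differ by 0.3 points, less than the scatter, so reckon the plateau as the large term and S as the correction to it. That puts the best time near 6.00 min, not at the end of the 2.5 h, with 41.1% of mono adduct as a reading. For the level of 20%, draw the chord from zero to the first reading, which gives 1.05 min; the curve bends, so expect it somewhat sooner.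

The forecast gave 0.11 h, 41.3% and 0.9 min, with the words "no later rise is expected before 2.5 h". The flask gives 0.103 h, 40.3% and 0.851 min.

    reagent + mono adduct → bis adduct (k = 0.0940 M⁻¹ min⁻¹)
    reagent + bis adduct → tris adduct (k = 0.430 M⁻¹ min⁻¹)
    starting material + reagent → mono adduct (k = 0.170 M⁻¹ min⁻¹)
    reagent + tris adduct → tetra adduct (k = 0.260 M⁻¹ min⁻¹)
    2 starting material → homo dimer (k = 0.0430 M⁻¹ min⁻¹)

At 0.0270 h this flask makes mono adduct 3.38 times as fast as it uses it up, each step taken net. By 1.25 h reagent, the limiting reagent, stands at 0% and mono adduct at 37.2%, the amount it still has at 2.50 h. The neighbour flask with 0.520 equiv of reagent tops at 29.5% and ends at 29.4%, an S of 0.113 times the scatter, where the run on this flask read 3.6 points, or 7.20 times.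

All runs were computed from invented constants, noise included.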